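Count the Z standing in the flask per Q charged, a turnover number of the Z present, because it tells what to charge next.

| flask | J | L | Q | D | remark | time |
|---|---|---|---|---|---|---|
| noon | 2 M | 2.4 M | 16 mM | 41 mM | the very flask that is asked about, followed so far |  |
| flask | 2.0 M | 2.40 M | 16 mM | 41 mM |  | 10 d |

noon run (percent of the J charged)

| time / d | Z / % |
|---|---|
| 0.250 | 28.8 |
| 0.833 | 44.7 |
| 1.25 | 48.9 |
| 2.00 | 53.3 |
| 3.00 | 54.9 |

(each reading ± 0.5 percentage points)

- the numbers in the tables scatter with a standard deviation of 0.5 percentage points
- the reaction counts as stopped when no species that holds the J changes by six tenths of a point or more over the second half of the time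

- which holds at 10 d: what has brought the reaction to rest, or that it has not come to rest (forward and back rates have come level / it is still moving / all of J has reacted / no working catalyst is left / L has run out first)
- Z at 10 d, in percent of the J charged
- amount of Z if the flask were left three thousand times as long, in percent of the J charged

The noon flask is this flask followed so far, and at its last reading, at 3.00 d, it stands at a count of 68.6 turnovers per Q charged. The first 0.250 d gave 36.0 of these, while the last day gave 2.00, so the flask is slowing hard. Two readings remain open: Q may quit after a fixed count, or forward and back rates may be coming level. Since that gain is still shrinking, allow it once more and commit to my own figure of 70.6 turnovers at 10 d.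

So add no Q to this flask, leave it standing, and charge the next flask with 0.50 M of J, holding L, Q, D and the time. That charge offers 31.2 turnovers, fewer than the 68.6 already counted, so under a fixed count Q has room to carry that J through to Z, whereas under a balance Z stops short of the full charge.

The forecast gives forward and back rates have come level, with Z at 56% (from 55.2% to 57.5%) at 10 d and 56% (from 55.2% to 60%) for the long wait: “I take equilibrium as the likelier one”.

The flask gives forward and back rates have come level, with Z at 56.7% at 10 d and 56.7% for the long wait.

    Q + D ⇌ G, settled at all times (K = 60.0 /M)
    Z + Q ⇌ X + Q, rate k2*[Q]*[Z] forward; the back reaction follows from the equilibrium constant (K = 0.540, k = 0.190 /M/min)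
    J + L + Q ⇌ Z + Q, rate k3*[J]*[L]*[Q] forward; the back reaction follows from the equilibrium constant (K = 6.90 /M, k = 0.0990 /M²/min)

Count this flask again: after the 68.6 of the last reading it stands at 70.9 turnovers of Z present at 10 d, and waiting longer adds nothing. Then count the neighbour charged with 0.50 M of J, where Z reaches 61.9%, which is 19.3 turnovers, fewer than this flask's 70.9 and fewer than the 31.2 its charge offers. Q stands at 35.2% of its charge there, with G at 64.8%, as Q does at 35.2% here, X holds 33.4% of the neighbour's J, and 4.7% of that J is still unreacted.

The readings were computed with made-up constants.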